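The route disconnects ring C at C4a–C4 and O1–C2. Ring A is fully substituted and, if O1 and the 5-OH are taken as like oxygens, symmetric about the C4a–C7 axis: C4a lies between the oxygens on C5 and C8a, and C6 and C8 carry matching methoxyls. One catalyst-free thermal condensation of 4,5,6-trimethoxyresorcinol (a single ring C–H between two equivalent hydroxyls) with an α-methoxy β-ketoester that already holds ring B and the C3 methoxyl should make both bonds, close the pyranone and leave the unused hydroxyl as the 5-OH. The ketoester carries the 2'-oxygen as an isopropyl ether, cleaved in the last step.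

Key step: step 5

Assumption: the target is a planar, achiral flavone without stereocentres, so no enantiocontrol is needed; the only stereocentre on the route (the α-carbon of the ketoester) is racemic and is destroyed in step 5.

Step 1
Reactants: 1 1,2,3-trimethoxybenzene
Product: 2 1,5-dibromo-2,3,4-trimethoxybenzene
Conditions: NBS (2.1 equiv), MeCN, 0 °C → rt
Reagents that add atoms: N-bromosuccinimide, O=C1CCC(=O)N1Br
Why: Electrophilic aromatic bromination, in which C4 and C6 are each ortho to one outer methoxyl and para to the other whereas C5 is para only to the twisted central methoxyl, so both bromines should enter at C4 and C6 and leave the hydrogen between them.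

Step 2
Reactants: 2 1,5-dibromo-2,3,4-trimethoxybenzene
Product: 3 4,5,6-trimethoxybenzene-1,3-diol
Conditions: Pd2(dba)3 (cat.), tBuXPhos (cat.), KOH (6 equiv), 1,4-dioxane/H2O (degassed), 100 °C; then 2 M HCl under Ar
Reagents that add atoms: potassium hydroxide, [K+].[OH-]
Why: Palladium-catalysed C–O coupling of aryl bromides with hydroxide (bulky biarylphosphine ligand) should turn both C–Br bonds, each with only one ortho substituent, into C–OH while the methyl ethers are inert to aqueous KOH; exclusion of air protects the easily oxidised bis-phenoxide until acidification.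

Step 3
Reactants: 4 2-hydroxy-4-methoxybenzoic acid
Product: 6 2-isopropoxy-4-methoxybenzoic acid, via isopropyl 2-isopropoxy-4-methoxybenzoate 5 (not isolated)
Conditions: 2-bromopropane (4 equiv), K2CO3, DMSO, 60 °C; then 5 M aq NaOH, 90 °C; HCl to pH 2
Reagents that add atoms: 2-bromopropane, CC(C)Br; sodium hydroxide, [Na+].[OH-]
Why: Williamson alkylation of the carboxylate and then of the hydrogen-bonded phenoxide (excess secondary bromide offsets E2 loss), followed by saponification in the same flask, which cleaves only the ester and leaves both aryl ethers intact.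

Step 4
Reactants: 6 2-isopropoxy-4-methoxybenzoic acid; 7 ethyl methoxyacetate
Product: 10 racemic ethyl 3-(2-isopropoxy-4-methoxyphenyl)-2-methoxy-3-oxopropanoate, via 2-isopropoxy-4-methoxybenzoyl chloride 8 (not isolated), via lithium enolate of ethyl methoxyacetate 9 (not isolated)
Conditions: 6, (COCl)2, cat. DMF, CH2Cl2, 0 °C → rt, evaporate; 7 (2.2 equiv), LiHMDS (2.2 equiv), THF, −78 °C, then crude 8, −78 → 0 °C; aq NH4Cl
Reagents that add atoms: none
Why: Crossed Claisen condensation run as C-acylation of a preformed lithium ester enolate by an aroyl chloride, in which the second equivalent of 9 deprotonates the more acidic β-ketoester as it forms and so suppresses double acylation; the new α-stereocentre arises racemic, is enolisable and later becomes sp2 C3, so it needs no control.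

Step 5
Reactants: 3 4,5,6-trimethoxybenzene-1,3-diol; 10 racemic ethyl 3-(2-isopropoxy-4-methoxyphenyl)-2-methoxy-3-oxopropanoate
Product: 13 5-hydroxy-2'-isopropoxy-3,6,7,8,4'-pentamethoxyflavone, via acylketene 11 (not isolated), via aryl diketone 12 (not isolated)
Conditions: neat melt, 10 (1.3 equiv), no catalyst, Ar sweep, 240–250 °C, EtOH and H2O distilled out (alternatively Ph2O, reflux)
Reagents that add atoms: none
Why: Heat should expel ethanol from 10 to give acylketene 11, whose ketene carbon is attacked by the one hydrogen-bearing ring carbon of 3 (doubly ortho-hydroxylated, phloroglucinol-like) to form C4a–C4 and give diketone 12; this is the Mentzer pyrone synthesis, the closest general type being thermal acylketene transacylation of β-ketoesters. Ring C then closes by 6-exo-trig addition of a phenolic oxygen of 12 to the B-ring aryl ketone carbonyl (O1–C2), followed by loss of water to the aromatic 4-pyranone. No stereocentre is created: the racemic α-carbon of 10 ends as sp2 C3. Three selectivities are needed: C- over O-acylation, chromone over coumarin closure, and a choice between the two hydroxyls. The first two rest on the acid-free thermal regime, in which an O-acylated aryl β-ketoester simply reverts to 11 while 12 is the sink and in which attack of the ring carbon on the hindered ortho-alkoxy aryl ketone (the coumarin path) lacks acid promotion; the third is void because the mirror plane through C2 and C5 of 3 makes both hydroxyls identical. The hydroxyl left over becomes the hydrogen-bonded 5-OH, and the isopropyl ether, stable at this temperature, keeps the 2'-oxygen from lactonising onto the ester.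

Step 6
Reactants: 13 5-hydroxy-2'-isopropoxy-3,6,7,8,4'-pentamethoxyflavone
Product: 14 5,2'-dihydroxy-3,6,7,8,4'-pentamethoxyflavone
Conditions: BCl3 (1 M in CH2Cl2, 3–4 equiv), CH2Cl2, −78 → 0 °C; then aq NaHCO3
Reagents that add atoms: none
Why: Lewis-acid dealkylation of an aryl sec-alkyl ether, in which BCl3 binds the 2'-oxygen and the isopropyl group leaves by SN1-like ionisation as 2-chloropropane at temperatures where primary methyl ethers do not react, while the 5-OH is held as its BCl2 chelate with the C4 carbonyl and is released on aqueous work-up.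

Compound list
1 | 1,2,3-trimethoxybenzene | COc1cccc(OC)c1OC | starting material
2 | 1,5-dibromo-2,3,4-trimethoxybenzene | COc1c(Br)cc(Br)c(OC)c1OC | intermediate
3 | 4,5,6-trimethoxybenzene-1,3-diol | COc1c(O)cc(O)c(OC)c1OC | intermediate
4 | 2-hydroxy-4-methoxybenzoic acid | COc1ccc(C(=O)O)c(O)c1 | starting material
5 | isopropyl 2-isopropoxy-4-methoxybenzoate | COc1ccc(C(=O)OC(C)C)c(OC(C)C)c1 | intermediate (not isolated)
6 | 2-isopropoxy-4-methoxybenzoic acid | COc1ccc(C(=O)O)c(OC(C)C)c1 | intermediate
7 | ethyl methoxyacetate | CCOC(=O)COC | starting material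
8 | 2-isopropoxy-4-methoxybenzoyl chloride | COc1ccc(C(=O)Cl)c(OC(C)C)c1 | intermediate (not isolated)
9 | lithium enolate of ethyl methoxyacetate (geometry immaterial) | CCOC(O[Li])=COC | intermediate (not isolated)
10 | ethyl 3-(2-isopropoxy-4-methoxyphenyl)-2-methoxy-3-oxopropanoate, racemic | CCOC(=O)C(OC)C(=O)c1ccc(OC)cc1OC(C)C | intermediate
11 | (2-isopropoxy-4-methoxybenzoyl)(methoxy)ketene | COC(=C=O)C(=O)c1ccc(OC)cc1OC(C)C | intermediate (not isolated)
12 | 1-(2,6-dihydroxy-3,4,5-trimethoxyphenyl)-3-(2-isopropoxy-4-methoxyphenyl)-2-methoxypropane-1,3-dione, racemic | COc1ccc(C(=O)C(OC)C(=O)c2c(O)c(OC)c(OC)c(OC)c2O)c(OC(C)C)c1 | intermediate (not isolated)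
13 | 5-hydroxy-2'-isopropoxy-3,6,7,8,4'-pentamethoxyflavone | COc1ccc(-c2oc3c(OC)c(OC)c(OC)c(O)c3c(=O)c2OC)c(OC(C)C)c1 | intermediate
14 | 5,2'-dihydroxy-3,6,7,8,4'-pentamethoxyflavone | COc1ccc(-c2oc3c(OC)c(OC)c(OC)c(O)c3c(=O)c2OC)c(O)c1 | target

Total step count: 6.
Longest linear sequence: 4 steps (steps 3, 4, 5, 6 from 4; equally steps 1, 2, 5, 6 from 1).

Steps most likely to fail

Step 5. The ketoester may only transesterify onto a hydroxyl of 3 without C–C bond formation, closure may take the coumarin direction, or the electron-rich resorcinol may degrade thermally before it reacts. The fallback sets out from 3, uses acid chloride 8 from step 4, and comes back at 13. Hoesch acylation of 3 with methoxyacetonitrile (ZnCl2, HCl gas, Et2O, 0 °C) should place the methoxyacetyl unit on the same ring carbon and precipitate 1-(2,6-dihydroxy-3,4,5-trimethoxyphenyl)-2-methoxyethan-1-iminium chloride F1. Hot water should hydrolyse this to 1-(2,6-dihydroxy-3,4,5-trimethoxyphenyl)-2-methoxyethan-1-one F2. Treatment of F2 with LiHMDS (4 equiv, THF, −78 °C) and then 8 should C-aroylate the ketone enolate of the trilithium salt and give diketone 12, this time isolated. Catalytic TsOH in warm toluene should then cyclodehydrate 12 to 13 (Baker–Venkataraman-type diketone route).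

Step 2. The reaction may stall after the first C–O coupling, protodebromination may compete, or the bis-phenoxide may be lost by oxidation in hot alkali. The fallback sets out from 2 and comes back at 3. Twofold Miyaura borylation (B2pin2, PdCl2(dppf), KOAc, dioxane, 90 °C) should give 2,2'-(4,5,6-trimethoxy-1,3-phenylene)bis(4,4,5,5-tetramethyl-1,3,2-dioxaborolane) F3. Oxidation of both C–B bonds (NaBO3·4H2O, THF/H2O, rt) should then deliver 3 under mild, nearly neutral conditions.

Step 6. Chelation-assisted loss of a methyl ether (the 3-methoxyl beside the carbonyl or the 6-methoxyl beside the boron-bound 5-oxygen) may compete with removal of the isopropyl group. The fallback sets out from 4 and comes back at 14. It replaces the protecting group by benzyl, so that the last step is a hydrogenolysis that cannot touch methyl ethers. Compound 4 with benzyl bromide and K2CO3 in DMF should give benzyl 2-(benzyloxy)-4-methoxybenzoate F4, saponified (NaOH, aq MeOH) to 2-(benzyloxy)-4-methoxybenzoic acid F5. Oxalyl chloride converts F5 into 2-(benzyloxy)-4-methoxybenzoyl chloride F6, which acylates enolate 9 as in step 4 to give ethyl 3-[2-(benzyloxy)-4-methoxyphenyl]-2-methoxy-3-oxopropanoate F7. Thermal condensation of F7 with 3 as in step 5 should run through [2-(benzyloxy)-4-methoxybenzoyl](methoxy)ketene F8 and 1-[2-(benzyloxy)-4-methoxyphenyl]-3-(2,6-dihydroxy-3,4,5-trimethoxyphenyl)-2-methoxypropane-1,3-dione F9 to 2'-(benzyloxy)-5-hydroxy-3,6,7,8,4'-pentamethoxyflavone F10. Hydrogenolysis of F10 (H2, 1 atm, Pd/C, EtOAc, rt) then gives 14.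

Further compounds
F1 | step 5 | 1-(2,6-dihydroxy-3,4,5-trimethoxyphenyl)-2-methoxyethan-1-iminium chloride | COCC(=[NH2+])c1c(O)c(OC)c(OC)c(OC)c1O.[Cl-]
F2 | step 5 | 1-(2,6-dihydroxy-3,4,5-trimethoxyphenyl)-2-methoxyethan-1-one | COCC(=O)c1c(O)c(OC)c(OC)c(OC)c1O
F3 | step 2 | 2,2'-(4,5,6-trimethoxy-1,3-phenylene)bis(4,4,5,5-tetramethyl-1,3,2-dioxaborolane) | COc1c(B2OC(C)(C)C(C)(C)O2)cc(B2OC(C)(C)C(C)(C)O2)c(OC)c1OC
F4 | step 6 | benzyl 2-(benzyloxy)-4-methoxybenzoate | COc1ccc(C(=O)OCc2ccccc2)c(OCc2ccccc2)c1
F5 | step 6 | 2-(benzyloxy)-4-methoxybenzoic acid | COc1ccc(C(=O)O)c(OCc2ccccc2)c1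
F6 | step 6 | 2-(benzyloxy)-4-methoxybenzoyl chloride | COc1ccc(C(=O)Cl)c(OCc2ccccc2)c1
F7 | step 6 | ethyl 3-[2-(benzyloxy)-4-methoxyphenyl]-2-methoxy-3-oxopropanoate, racemic | CCOC(=O)C(OC)C(=O)c1ccc(OC)cc1OCc1ccccc1
F8 | step 6 | [2-(benzyloxy)-4-methoxybenzoyl](methoxy)ketene | COC(=C=O)C(=O)c1ccc(OC)cc1OCc1ccccc1
F9 | step 6 | 1-[2-(benzyloxy)-4-methoxyphenyl]-3-(2,6-dihydroxy-3,4,5-trimethoxyphenyl)-2-methoxypropane-1,3-dione, racemic | COc1ccc(C(=O)C(OC)C(=O)c2c(O)c(OC)c(OC)c(OC)c2O)c(OCc2ccccc2)c1
F10 | step 6 | 2'-(benzyloxy)-5-hydroxy-3,6,7,8,4'-pentamethoxyflavone | COc1ccc(-c2oc3c(OC)c(OC)c(OC)c(O)c3c(=O)c2OC)c(OCc2ccccc2)c1
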